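We begin from a neighbour of these flasks, one with less initiator, and ask what such a change moves: how fast the chain clears coupling partner.

    starting material + initiating radical → capped initiator + first chain carrier (k1 = 13000 M⁻¹ s⁻¹)
    initiator → 2 initiating radical (k2 = 3.9 × 10⁻⁴ min⁻¹)
    starting material + second chain carrier → by-product + first chain carrier (k3 = 17000 M⁻¹ s⁻¹)
    coupling partner + first chain carrier ⇌ product + second chain carrier (K4 = 0.67, k4 = 31000 M⁻¹ min⁻¹)
    2 second chain carrier → ended chains A (k5 = 9 × 10⁶ M⁻¹ s⁻¹)
    2 first chain carrier → ended chains B (k6 = 2 × 10⁶ M⁻¹ s⁻¹)
    first chain carrier → ended carrier (k7 = 4.4 min⁻¹)
    starting material ⇌ dormant form (K8 = 2.0, k8 = 8.3 × 10⁻⁴ min⁻¹)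
    coupling partner → decomposed reagent (k9 = 1.3 × 10⁻⁴ min⁻¹)

in all of them: initiator 0.38 mM
- red: starting material 0.015 M; coupling partner 0.0158 M; time 20 h; a closed flask charged with all of it at once and left for 20 h
- ochre: starting material 0.015 M; coupling partner 0.0158 M; a single well-mixed tank run continuously and read at steady state, 20 h in it on average
- blue: starting material 0.015 M; coupling partner 0.0158 M (fed, over 16.0 h); time 20 h; a stirred flask in which coupling partner is dosed at a steady rate over 16.0 h without added volume, worked up at 20 h
- grey: starting material 0.015 M (fed, over 16.0 h); coupling partner 0.0158 M; time 20 h; a stirred flask in which starting material is dosed at a steady rate over 16.0 h without added volume, worked up at 20 h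

- the set-up with the highest amount of product at the outlet or at the end, in percent of the starting material put in ("none" if the first two lie within 2 percentage points) (red / ochre / blue / grey / none)
- amount of product at the outlet or at the end, in percent of the starting material put in, red
- amount of product at the outlet or at the end, in percent of the starting material put in, ochre
- amount of product at the outlet or at the end, in percent of the starting material put in, blue
- amount of product at the outlet or at the end, in percent of the starting material put in, grey

- percent here means starting material units held: one ended chains B counts as two
- two of one species on the left: rate k times its square, two consumed each time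
- the stated concentrations are those of everything mixed, before any reaction; amounts are the same in each set-up
- the feed brings no volume worth counting
- run time (red): 20 h

We climb the ladder from the fastest rung. At the charge, second chain carrier meets starting material at 15300 min⁻¹, and first chain carrier meets coupling partner at 490 min⁻¹, which is far slower, so at the charge first chain carrier is the resting state. It ends by itself at 4.4 min⁻¹, well below that, by a factor of 111. That ending takes 13.6 s, far shorter than the initiator half-life of 30 h, so the level x of first chain carrier keeps pace with initiation, two radicals per initiator lost. We take initiator at mid-run, 0.301 mM, which gives initiation of 2.35 × 10⁻⁷ M min⁻¹. Against it stand first-order ending and pairwise ending, the latter a times x squared with a = 2.40 × 10⁸ M⁻¹ min⁻¹. With h = 9.17 × 10⁻⁹ M, half of the first-order constant over a, the balance gives x as the root of h squared plus initiation over a, less h: x = 2.34 × 10⁻⁸ M.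

Our quantity is the chain clearance κ, the coupling step's rate constant times x, a pseudo-first-order rate constant for coupling partner: 7.26 × 10⁻⁴ min⁻¹. Its half-life of 15.9 h is shorter than the 89 h of decay, and the two add to a total loss rate s = 8.56 × 10⁻⁴ min⁻¹, so we reckon product as the share κ/s of the coupling partner lost.

Red then gives 57.3 %. Blue, the same loss rate on a dosed charge, gives 39.7 %. In ochre, the tank balance puts initiator at 0.259 mM, so κ is 6.59 × 10⁻⁴ min⁻¹ and the tank gives 42.8 %. Grey starts with no starting material in the flask, while our reckoning for red takes it as present from the start, so for grey we commit to the red figure as a ceiling: 57.3 %. By hand, then, red stands above ochre and ochre above blue, while grey stays unplaced.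

The forecast names red, with 56 % for red, 41 % for ochre, 37 % for blue and 52 % for grey, on the ground that “The batch keeps both partners concentrated early and so wins”. Where we gave grey a ceiling, it gave a figure.

The simulation gives red as best: red 55.5 %, ochre 41.3 %, blue 37.3 %, grey 52.4 %.

Red keeps 38 % of its coupling partner, and the loss rate s had left 35.8 %. Now take the grey flask with initiator cut to 1.5 × 10⁻⁴ M. The same balance gives κ = 3.88 × 10⁻⁴ min⁻¹, about half of the first value, and the ceiling drops to 36.5 %. That flask gave 34.2 %, with 39.4 % of the charge left as starting material.

All constants are made up; what happens was integrated by code.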